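Count the nucleophile first, said the chair, opening the short meeting on this flask.

| setting | amber | grey | violet | flask |
|---|---|---|---|---|
| electrophile | 26 mM | 26 mM | 26 mM | 26 mM |
| nucleophile | 2 equiv | 2 equiv | 2 equiv | 2.00 equiv |
| buffer base | 4.2 equiv | 6.6 equiv | 3 equiv | 3.00 equiv |
| buffer acid | 0.30 equiv | 0.30 equiv | 0.15 equiv | 0.300 equiv |
| remark | run made earlier | run made earlier | run made earlier |  |
| time |  |  |  | 10 h |

- amber (time / h: electrophile / %, product / %): 1.00: 22.0, 82.3; 2.50: 16.3, 85.3; 3.00: 14.6, 83.7; 5.00: 13.9, 84.9; 6.00: 13.3, 87.4; 8.00: 12.2, 85.5
- grey (time / h: electrophile / %, product / %): 1.00: 20.5, 78.6; 2.50: 16.0, 85.1; 3.00: 16.5, 84.6; 5.00: 13.9, 85.2; 6.00: 13.4, 86.9; 8.00: 12.3, 86.9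
- violet (time / h: electrophile / %, product / %): 0.667: 21.1, 80.9; 1.33: 13.3, 87.1; 2.50: 9.6, 91.4; 4.00: 6.7, 90.5; 8.00: 5.8, 91.1

(readings scatter by 1 percentage point)

- acid is the free proton; pH is minus the decimal logarithm of its molar concentration
- reactions considered so far: electrophile + nucleophile -> acid + product + leaving group; protonated nucleophile <-> nucleophile + acid; buffer acid <-> buffer base + acid
- the earlier runs do not show the pH; that part of a forecast is a guess

- part of the electrophile that has reacted at 10 h
- pH of the solution at 10 h

The first speaker read the runs. Amber and grey carried 4.2 equiv and 6.6 equiv of buffer base, yet at 8.00 h they held 12.2% and 12.3% of electrophile. Violet, with half the buffer acid of amber, held 5.8% at 8.00 h.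

The second speaker offered a rule, and the meeting adopted it as its own reckoning. Suppose nucleophile takes acid ahead of buffer base. Then the buffer acid charged protonates nucleophile at the start. After that, each electrophile that reacts costs two nucleophile: one goes into product, and one takes the acid set free. Nucleophile is then the limiting reagent. She named the stall conversion, nucleophile charged less buffer acid charged, divided by two, 85.0% of the electrophile for this flask and for amber. For violet it gives 92.5%.

The last electrophile readings put amber at 87.8% reacted and violet at 94.2%, each a little above its stall, with the readings still falling. This flask has the stall of amber, so the meeting committed to about 87.8% at 10 h. The chair noted that pH goes as the logarithm of buffer base over buffer acid, but no run gives the constant, so pH stayed open.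

The forecast gave 89% and pH 8, holding that “extra base does nothing”.

The flask gives 86.9% and pH 6.89.

    electrophile + nucleophile → acid + product + leaving group (k = 141 M⁻¹ h⁻¹)
    protonated nucleophile ⇌ nucleophile + acid, settled at all times (K = 4.00 × 10⁻¹⁰ M)
    buffer acid ⇌ buffer base + acid, settled at all times (K = 1.00 × 10⁻⁵ M)

The constant of buffer acid stands 4.40 powers of ten above that of protonated nucleophile, and the flask stands 1.9 percentage points above its stall conversion. Take a neighbouring flask, the same but with 0.510 equiv of buffer acid. Its stall conversion is 74.5%. At 10 h that neighbour has reacted 77.6%, which is 3.1 points above the stall, with 0.13% of its nucleophile left.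

The readings were generated by integration on assumed constants, and the scatter is random.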